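The route rests on cutting the bond between the ipso carbon of the 3,5-dibromo-4-methoxyphenyl ring and the carbinol carbon. A catalytic enantioselective aryl transfer from an aryltitanium reagent to the formyl group on C3 of a fully assembled (Z)-5-benzylidene butenolide forms this bond and sets the only stereocentre (S) in one operation. The step exploits the butenolide ring: the C3 formyl carbon is the sole aldehyde, C4 is fully substituted and C5 is an sp2 ylidene carbon, so conjugate addition and base-induced loss of the new carbinol are both closed off. The precursor is a bis-silylated 3-formyl butenolide, made from 3,4-dibromofuran-2(5H)-one by Suzuki coupling, bromination, vinylogous aldol condensation and formylation.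

Key step: step 7

Remark: 3,4-dibromofuran-2(5H)-one (1) is taken as a purchased compound, and the sense of induction in step 7 is assigned by analogy with titanium–BINOLate additions, in which the (S)-ligand directs attack to the Si face of an aldehyde (TBS = tert-butyldimethylsilyl).

Step 1
Reactants: 1 3,4-dibromofuran-2(5H)-one; 2 (4-hydroxyphenyl)boronic acid
Product: 3 3-bromo-4-(4-hydroxyphenyl)furan-2(5H)-one
Conditions: PdCl2(PPh3)2 (5 mol %), CsF, BnEt3NCl, toluene/H2O, rt
Reagents that add atoms: none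
Why: Suzuki–Miyaura coupling, in which zerovalent palladium should insert selectively into the C4–Br bond (the β-position of the unsaturated lactone, a vinylogous acyl bromide) and leave the C3–Br bond for later use.

Step 2
Reactants: 3 3-bromo-4-(4-hydroxyphenyl)furan-2(5H)-one
Product: 4 3-bromo-4-(3-bromo-4-hydroxyphenyl)furan-2(5H)-one
Conditions: NBS (1.0 equiv), MeCN, 0 °C to rt
Reagents that add atoms: N-bromosuccinimide, O=C1CCC(=O)N1Br
Why: Electrophilic aromatic bromination, in which the free phenol directs one bromine to its ortho position (para is blocked) and one equivalent of NBS should stop at the mono-bromide because the first bromine deactivates the ring.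

Step 3
Reactants: 4 3-bromo-4-(3-bromo-4-hydroxyphenyl)furan-2(5H)-one; 5 3-bromo-4-hydroxybenzaldehyde
Product: 9 (5Z)-3-bromo-4-{3-bromo-4-[(tert-butyldimethylsilyl)oxy]phenyl}-5-({3-bromo-4-[(tert-butyldimethylsilyl)oxy]phenyl}methylidene)furan-2(5H)-one, via silylated aldehyde 6 (not isolated), via silyloxyfuran 7 (not isolated), via aldol silyl ether 8 (not isolated)
Conditions: TBSOTf (4 equiv), iPr2NEt (5 equiv), CH2Cl2, 0 °C to rt; then DBU (2 equiv), rt
Reagents that add atoms: tert-butyldimethylsilyl trifluoromethanesulfonate, CC(C)(C)[Si](C)(C)OS(=O)(=O)C(F)(F)F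
Why: Vinylogous Mukaiyama aldol condensation, in which TBSOTf silylates both phenols and turns the butenolide into its 2-silyloxyfuran, this attacks the silyl-activated aldehyde through C5, and DBU then removes silanol by E1cB elimination to give the thermodynamically preferred Z-alkene with the aryl group on the side of the ring oxygen and away from the C4 aryl group.

Step 4
Reactants: 9 (5Z)-3-bromo-4-{3-bromo-4-[(tert-butyldimethylsilyl)oxy]phenyl}-5-({3-bromo-4-[(tert-butyldimethylsilyl)oxy]phenyl}methylidene)furan-2(5H)-one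
Product: 10 (5Z)-4-{3-bromo-4-[(tert-butyldimethylsilyl)oxy]phenyl}-5-({3-bromo-4-[(tert-butyldimethylsilyl)oxy]phenyl}methylidene)-2-oxo-2,5-dihydrofuran-3-carbaldehyde
Conditions: Pd(PPh3)4 (5 mol %), CO (3 atm), Bu3SnH (1.1 equiv, slow addition), THF, 50 °C
Reagents that add atoms: carbon monoxide, [C-]#[O+]
Why: Palladium-catalysed reductive carbonylation (formylation), in which oxidative addition to zerovalent palladium is expected at the electron-poor alkenyl C3–Br bond rather than at the two electron-rich aryl C–Br bonds flanked by bulky silyloxy groups, and CO insertion followed by hydride transfer from tin gives the aldehyde.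

Step 5
Reactants: 11 2,6-dibromophenol
Product: 12 2,6-dibromo-4-iodophenol
Conditions: NIS (1.05 equiv), TsOH (cat.), MeCN, rt
Reagents that add atoms: N-iodosuccinimide, O=C1CCC(=O)N1I
Why: Electrophilic aromatic iodination, for which the only open activated position of the phenol is para to the hydroxy group.

Step 6
Reactants: 12 2,6-dibromo-4-iodophenol
Product: 13 1,3-dibromo-5-iodo-2-methoxybenzene
Conditions: MeI, K2CO3, acetone, reflux
Reagents that add atoms: iodomethane, CI
Why: Williamson ether synthesis, in which the acidic 2,6-dibromophenol is deprotonated by K2CO3 and methylated on oxygen.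

Step 7
Reactants: 10 (5Z)-4-{3-bromo-4-[(tert-butyldimethylsilyl)oxy]phenyl}-5-({3-bromo-4-[(tert-butyldimethylsilyl)oxy]phenyl}methylidene)-2-oxo-2,5-dihydrofuran-3-carbaldehyde; 13 1,3-dibromo-5-iodo-2-methoxybenzene
Product: 16 (5Z)-4-{3-bromo-4-[(tert-butyldimethylsilyl)oxy]phenyl}-5-({3-bromo-4-[(tert-butyldimethylsilyl)oxy]phenyl}methylidene)-3-[(S)-(3,5-dibromo-4-methoxyphenyl)(hydroxy)methyl]furan-2(5H)-one, via arylmagnesium chloride 14 (not isolated), via aryltitanium triisopropoxide 15 (not isolated)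
Conditions: 13 (1.8 equiv), iPrMgCl·LiCl, THF, –40 °C; ClTi(OiPr)3, –40 to 0 °C; then 10, (S)-3-(3,5-diphenylphenyl)-H8-BINOL (5 mol %), Ti(OiPr)4, CH2Cl2, 0 °C; aq. NH4Cl
Reagents that add atoms: none
Why: Iodine–magnesium exchange at the C–I bond (much faster than at either C–Br bond at –40 °C) and transmetalation give the aryltitanium triisopropoxide, whose aryl group is transferred to the formyl carbon of 10 within the chiral titanium complex of the (S)-configured 3-aryl-H8-BINOL ligand. The closest known reaction type is the catalytic enantioselective addition of aryltitanium triisopropoxides to aromatic and α-branched α,β-unsaturated aldehydes under 3-substituted H8-BINOL–titanium catalysis. No ring is closed. The single new stereocentre is under catalyst control alone: the (S)-ligand should deliver the aryl group to the Si face of the formyl group, which gives the (S)-carbinol because the priorities are OH > butenolide C3 > aryl > H. The step needs 1,2-addition to the aldehyde in preference to attack at the lactone carbonyl or at the conjugated C4 and benzylidene carbons; the low reactivity of aryltitanium triisopropoxides toward esters and Michael acceptors and the fully substituted C4 secure this. Since C5 is already an sp2 ylidene carbon, no γ-hydrogen remains from which the new carbinol could later be eliminated.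

Step 8
Reactants: 16 (5Z)-4-{3-bromo-4-[(tert-butyldimethylsilyl)oxy]phenyl}-5-({3-bromo-4-[(tert-butyldimethylsilyl)oxy]phenyl}methylidene)-3-[(S)-(3,5-dibromo-4-methoxyphenyl)(hydroxy)methyl]furan-2(5H)-one
Product: 17 (5Z)-4-(3-bromo-4-hydroxyphenyl)-5-[(3-bromo-4-hydroxyphenyl)methylidene]-3-[(S)-(3,5-dibromo-4-methoxyphenyl)(hydroxy)methyl]furan-2(5H)-one
Conditions: TBAF (2.2 equiv), AcOH (2.2 equiv), THF, 0 °C
Reagents that add atoms: none
Why: Fluoride-induced cleavage of the two aryl silyl ethers, buffered with acetic acid so that neither the methyl ether, the lactone nor the carbinol stereocentre is exposed to base.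

Compound list
1 | 3,4-dibromofuran-2(5H)-one | O=C1OCC(Br)=C1Br | starting material
2 | (4-hydroxyphenyl)boronic acid | OB(O)c1ccc(O)cc1 | starting material
3 | 3-bromo-4-(4-hydroxyphenyl)furan-2(5H)-one | O=C1OCC(c2ccc(O)cc2)=C1Br | intermediate
4 | 3-bromo-4-(3-bromo-4-hydroxyphenyl)furan-2(5H)-one | O=C1OCC(c2ccc(O)c(Br)c2)=C1Br | intermediate
5 | 3-bromo-4-hydroxybenzaldehyde | O=Cc1ccc(O)c(Br)c1 | starting material
6 | 3-bromo-4-[(tert-butyldimethylsilyl)oxy]benzaldehyde (formed in the flask in step 3) | O=Cc1ccc(O[Si](C)(C)C(C)(C)C)c(Br)c1 | intermediate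
7 | 3-bromo-4-{3-bromo-4-[(tert-butyldimethylsilyl)oxy]phenyl}-2-[(tert-butyldimethylsilyl)oxy]furan (formed in the flask in step 3) | CC(C)(C)[Si](C)(C)Oc1occ(-c2ccc(O[Si](C)(C)C(C)(C)C)c(Br)c2)c1Br | intermediate
8 | 3-bromo-4-{3-bromo-4-[(TBS)oxy]phenyl}-5-[{3-bromo-4-[(TBS)oxy]phenyl}{(TBS)oxy}methyl]furan-2(5H)-one, mixture of diastereomers (formed in the flask in step 3) | O=C1OC(C(O[Si](C)(C)C(C)(C)C)c2ccc(O[Si](C)(C)C(C)(C)C)c(Br)c2)C(c2ccc(O[Si](C)(C)C(C)(C)C)c(Br)c2)=C1Br | intermediate
9 | (5Z)-3-bromo-4-{3-bromo-4-[(tert-butyldimethylsilyl)oxy]phenyl}-5-({3-bromo-4-[(tert-butyldimethylsilyl)oxy]phenyl}methylidene)furan-2(5H)-one | O=C1O/C(=C\c2ccc(O[Si](C)(C)C(C)(C)C)c(Br)c2)C(c2ccc(O[Si](C)(C)C(C)(C)C)c(Br)c2)=C1Br | intermediate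
10 | (5Z)-4-{3-bromo-4-[(tert-butyldimethylsilyl)oxy]phenyl}-5-({3-bromo-4-[(tert-butyldimethylsilyl)oxy]phenyl}methylidene)-2-oxo-2,5-dihydrofuran-3-carbaldehyde | O=CC1=C(c2ccc(O[Si](C)(C)C(C)(C)C)c(Br)c2)/C(=C/c2ccc(O[Si](C)(C)C(C)(C)C)c(Br)c2)OC1=O | intermediate
11 | 2,6-dibromophenol | Oc1c(Br)cccc1Br | starting material
12 | 2,6-dibromo-4-iodophenol | Oc1c(Br)cc(I)cc1Br | intermediate
13 | 1,3-dibromo-5-iodo-2-methoxybenzene | COc1c(Br)cc(I)cc1Br | intermediate
14 | (3,5-dibromo-4-methoxyphenyl)magnesium chloride, LiCl complex (formed in the flask in step 7) | COc1c(Br)cc([Mg]Cl)cc1Br | intermediate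
15 | (3,5-dibromo-4-methoxyphenyl)titanium triisopropoxide (formed in the flask in step 7) | COc1c(Br)cc([Ti](OC(C)C)(OC(C)C)OC(C)C)cc1Br | intermediate
16 | (5Z)-4-{3-bromo-4-[(tert-butyldimethylsilyl)oxy]phenyl}-5-({3-bromo-4-[(tert-butyldimethylsilyl)oxy]phenyl}methylidene)-3-[(S)-(3,5-dibromo-4-methoxyphenyl)(hydroxy)methyl]furan-2(5H)-one | COc1c(Br)cc([C@H](O)C2=C(c3ccc(O[Si](C)(C)C(C)(C)C)c(Br)c3)/C(=C/c3ccc(O[Si](C)(C)C(C)(C)C)c(Br)c3)OC2=O)cc1Br | intermediate
17 | (5Z)-4-(3-bromo-4-hydroxyphenyl)-5-[(3-bromo-4-hydroxyphenyl)methylidene]-3-[(S)-(3,5-dibromo-4-methoxyphenyl)(hydroxy)methyl]furan-2(5H)-one (CID71459453) | COc1c(Br)cc([C@H](O)C2=C(c3ccc(O)c(Br)c3)/C(=C/c3ccc(O)c(Br)c3)OC2=O)cc1Br | target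

Total step count: 8
Longest linear sequence: 6 steps (steps 1, 2, 3, 4, 7 and 8)

Steps most likely to fail

1. Step 4. Oxidative addition at one of the aryl C–Br bonds, hydrodebromination at C3 before CO insertion, or tin hydride conjugate reduction of the dienyl lactone may compete with formylation. The fallback introduces the one-carbon unit before any aryl bromide is present and unveils the aldehyde by oxidative cleavage. It sets out from 3: Stille coupling with tributyl(vinyl)stannane (Pd(PPh3)4, toluene, 90 °C) would give 3-ethenyl-4-(4-hydroxyphenyl)furan-2(5H)-one F1. NBS (MeCN, 0 °C) would then give 4-(3-bromo-4-hydroxyphenyl)-3-ethenylfuran-2(5H)-one F2. The conditions of step 3 with 5 would lead through the silyloxyfuran F3 and the aldol silyl ether F4 to the (5Z)-3-ethenyl benzylidene butenolide F5. Lemieux–Johnson cleavage of the terminal vinyl group (OsO4 cat., NaIO4, 2,6-lutidine, dioxane/H2O) would come back to the route at 10.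

2. Step 7. Poor facial selectivity may result if the neighbouring lactone carbonyl chelates titanium and distorts the usual transition state, and an uncatalysed background addition promoted by magnesium salts may erode the enantiomeric purity. The fallback sets the stereocentre by reduction instead. It sets out from 10 and 13: the aryltitanium reagent 15 added without the chiral ligand (CH2Cl2, 0 °C) would give the racemic carbinol F6. Dess–Martin periodinane (CH2Cl2, rt) would give the 3-aroyl butenolide F7. Corey–Bakshi–Shibata reduction (the enantiomer of 2-methyl-CBS-oxazaborolidine that gives the (S)-carbinol, catecholborane, toluene, –78 °C), with the doubly flanked butenolide carbon taken as the large group, would come back to the route at 16.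

3. Step 3. Silylation, aldol addition and elimination in one flask may interfere with each other: incomplete phenol silylation, loss of aryl silyl ethers to DBU, or incomplete equilibration to the Z-alkene. The fallback runs the sequence stepwise through a lithium dienolate. It sets out from 4 and 5: TBSCl/imidazole (DMF, rt) on each would give 3-bromo-4-{3-bromo-4-[(tert-butyldimethylsilyl)oxy]phenyl}furan-2(5H)-one F8 and the aldehyde 6 as an isolated compound. LiHMDS (THF, –78 °C) followed by 6 would give the C5 aldol F9. MsCl/Et3N (CH2Cl2, 0 °C) would give the mesylate F10, which DBU would eliminate to come back to the route at 9.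

Further compounds
F1 | step 4 | 3-ethenyl-4-(4-hydroxyphenyl)furan-2(5H)-one | O=C1OCC(c2ccc(O)cc2)=C1C=C
F2 | step 4 | 4-(3-bromo-4-hydroxyphenyl)-3-ethenylfuran-2(5H)-one | O=C1OCC(c2ccc(O)c(Br)c2)=C1C=C
F3 | step 4 | 4-{3-bromo-4-[(tert-butyldimethylsilyl)oxy]phenyl}-2-[(tert-butyldimethylsilyl)oxy]-3-ethenylfuran | CC(C)(C)[Si](C)(C)Oc1occ(-c2ccc(O[Si](C)(C)C(C)(C)C)c(Br)c2)c1C=C
F4 | step 4 | 4-{3-bromo-4-[(TBS)oxy]phenyl}-5-[{3-bromo-4-[(TBS)oxy]phenyl}{(TBS)oxy}methyl]-3-ethenylfuran-2(5H)-one, mixture of diastereomers | O=C1OC(C(O[Si](C)(C)C(C)(C)C)c2ccc(O[Si](C)(C)C(C)(C)C)c(Br)c2)C(c2ccc(O[Si](C)(C)C(C)(C)C)c(Br)c2)=C1C=C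
F5 | step 4 | (5Z)-4-{3-bromo-4-[(tert-butyldimethylsilyl)oxy]phenyl}-5-({3-bromo-4-[(tert-butyldimethylsilyl)oxy]phenyl}methylidene)-3-ethenylfuran-2(5H)-one | O=C1O/C(=C\c2ccc(O[Si](C)(C)C(C)(C)C)c(Br)c2)C(c2ccc(O[Si](C)(C)C(C)(C)C)c(Br)c2)=C1C=C
F6 | step 7 | racemic (5Z)-4-{3-bromo-4-[(tert-butyldimethylsilyl)oxy]phenyl}-5-({3-bromo-4-[(tert-butyldimethylsilyl)oxy]phenyl}methylidene)-3-[(3,5-dibromo-4-methoxyphenyl)(hydroxy)methyl]furan-2(5H)-one | COc1c(Br)cc(C(O)C2=C(c3ccc(O[Si](C)(C)C(C)(C)C)c(Br)c3)/C(=C/c3ccc(O[Si](C)(C)C(C)(C)C)c(Br)c3)OC2=O)cc1Br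
F7 | step 7 | (5Z)-4-{3-bromo-4-[(tert-butyldimethylsilyl)oxy]phenyl}-5-({3-bromo-4-[(tert-butyldimethylsilyl)oxy]phenyl}methylidene)-3-(3,5-dibromo-4-methoxybenzoyl)furan-2(5H)-one | COc1c(Br)cc(C(=O)C2=C(c3ccc(O[Si](C)(C)C(C)(C)C)c(Br)c3)/C(=C/c3ccc(O[Si](C)(C)C(C)(C)C)c(Br)c3)OC2=O)cc1Br
F8 | step 3 | 3-bromo-4-{3-bromo-4-[(tert-butyldimethylsilyl)oxy]phenyl}furan-2(5H)-one | O=C1OCC(c2ccc(O[Si](C)(C)C(C)(C)C)c(Br)c2)=C1Br
F9 | step 3 | 3-bromo-4-{3-bromo-4-[(tert-butyldimethylsilyl)oxy]phenyl}-5-[{3-bromo-4-[(tert-butyldimethylsilyl)oxy]phenyl}(hydroxy)methyl]furan-2(5H)-one, mixture of diastereomers | O=C1OC(C(O)c2ccc(O[Si](C)(C)C(C)(C)C)c(Br)c2)C(c2ccc(O[Si](C)(C)C(C)(C)C)c(Br)c2)=C1Br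
F10 | step 3 | {3-bromo-4-[(tert-butyldimethylsilyl)oxy]phenyl}(4-bromo-3-{3-bromo-4-[(tert-butyldimethylsilyl)oxy]phenyl}-5-oxo-2,5-dihydrofuran-2-yl)methyl methanesulfonate, mixture of diastereomers | O=C1OC(C(OS(C)(=O)=O)c2ccc(O[Si](C)(C)C(C)(C)C)c(Br)c2)C(c2ccc(O[Si](C)(C)C(C)(C)C)c(Br)c2)=C1Br
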